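The constants of this flask are hidden, but one kind can be approached from the readings: the equilibrium constant that says how much target a temperature will hold.

| flask | solid substrate | reagent | temperature | remark | time |
|---|---|---|---|---|---|
| ash | 38 mM | 31 mM | 35 °C | run made earlier |  |
| cedar | 38 mM | 68 mM | 60 °C | run made earlier |  |
| teal | 38 mM | 45.6 mM | 60 °C |  | 10 h |
| blue | 38 mM | 45.6 mM | 40 °C |  | 10 h |
| red | 38 mM | 45.6 mM |  | at 80 °C until 8.0 h, from then on at 40 °C | 10 h |
| grey | 38 mM | 45.6 mM | 80 °C |  | 10 h |

| ash: time / h | ash: target / % | cedar: time / h | cedar: target / % |
|---|---|---|---|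
| 2.50 | 2 | 1.50 | 13 |
| 5.00 | 9 | 3.00 | 29 |
| 8.00 | 20 | 5.00 | 46 |
| 15.0 | 39 | 6.00 | 45 |
| 30.0 | 54 | 8.00 | 42 |

(each reading ± 1.5 percentage points)

1. the flask with the highest amount of target, in percent of the solid substrate charged ("all alike" if they lie within 1.5 percentage points) (teal / blue / red / grey / all alike)
2. final target, as a percentage of the solid substrate charged, in teal
3. final target, as a percentage of the solid substrate charged, in blue
4. final target, as a percentage of the solid substrate charged, in red
5. final target, as a percentage of the solid substrate charged, in grey

- given per volume of solution although it is solid: solid substrate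
- what was read earlier has a scatter of 1.5 percentage points, one standard deviation
- at the start none of the solid substrate is in solution
- what has only dissolved of solid substrate counts as not reacted

I measure target by the logarithm of its odds, target over the rest of the charge, so that half against half is the zero of my scale. The readings form a ladder. On the fastest rung, target climbs in cedar at 60 °C for 5.00 h, up to a reading of 46 %. On the next rung, cedar slides to 42 % at 8.00 h. On the slowest rung, ash at 35 °C is still rising at 30.0 h, a much longer time.

So the last ash reading gives odds of 1.17, which I hold as a lower bound because ash is climbing. The last cedar reading gives 0.724, an upper bound because cedar is falling. The drop in the logarithm of the odds per degree between them is the odds slope, 0.0193 K⁻¹, and I read it as the gentlest slope these bounds allow.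

Carried along the line past cedar, the slope gives odds of 0.492 at 80 °C, so I cap grey at 33.0 %. At 40 °C, between the two runs, the line gives odds of 1.07, or 51.6 %, which I take as an estimate and not as a cap. My own reckoning puts teal near cedar's last reading and red somewhere above grey, with 2.00 h to spend at 40 °C. Blue is warmer and richer in reagent than ash, so I place it between 39 % and that estimate, and I lean towards blue as the highest flask.

The forecast differs: it names teal, with teal 42 %, blue 35 %, red 19 % and grey 16 %, and says that red “then nearly freezes”.

The flasks give teal 40.5 %, blue 47.1 %, red 34.3 % and grey 27.8 %, so blue holds the most.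

    solid substrate ⇌ starting material, rate k1*(cs1 - [starting material]) while solid is left; crystals form when [starting material] > cs1 (solubility = 26.0 mM, k = 0.380 h⁻¹)
    starting material + by-product → side product (k = 5.00 L mol⁻¹ h⁻¹, Ea = 60.0 kJ mol⁻¹)
    starting material + reagent → intermediate + by-product (k = 51.0 L mol⁻¹ h⁻¹, Ea = 62.0 kJ mol⁻¹)
    intermediate ⇌ isomer of the product (K = 2.70, k = 0.920 h⁻¹, Ea = 95.0 kJ mol⁻¹, ΔH = −6.00 kJ mol⁻¹)
    intermediate ⇌ target (K = 2.80, k = 2.60 h⁻¹, Ea = 90.0 kJ mol⁻¹, ΔH = −32.0 kJ mol⁻¹)
    (constants at 60 °C)

Grey is under thermodynamic control: its target stands at 27.8 % after 10.0 h and 27.8 % after 100 h, below the 33.0 % that the odds slope of 0.0193 K⁻¹ allowed. The way back from target to intermediate holds it there, for without that step grey gives 92.5 %. The same line gave the estimate of 51.6 % for 40 °C. Red, cooled to that temperature, goes from 27.8 % at 8.00 h to 34.3 % at 10.0 h, and after 100 h it reaches 53.8 %.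

All runs stem from a simulated flask from invented constants, and the scatter is random.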